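Mirror images cannot be expected to react alike over a single-handed free catalyst, and the last pair of readings in each run below shows the difference.

| flask | left-handed substrate | right-handed substrate | coupling partner | precatalyst | remark | time |
|---|---|---|---|---|---|---|
| winter | 0.020 M | 0.020 M | 0.55 equiv | 3.1 mol% | run made earlier |  |
| summer | 0.020 M | 0.020 M | 0.83 equiv | 3.1 mol% | run made earlier |  |
| flask | 0.020 M | 0.020 M | 1.10 equiv | 3.1 mol% |  | 1.5 h |

| run | time / min | left-handed substrate / % | right-handed substrate / % |
|---|---|---|---|
| winter | 12.0 | 48.6 | 48.8 |
| winter | 30.0 | 47.9 | 48.7 |
| winter | 60.0 | 44.4 | 47.6 |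
| winter | 90.0 | 41.4 | 46.4 |
| summer | 8.00 | 49.0 | 49.8 |
| summer | 15.0 | 48.5 | 48.9 |
| summer | 40.0 | 44.4 | 48.1 |
| summer | 90.0 | 37.8 | 45.5 |

(readings scatter by 0.5 percentage points)
1. part of the left-handed substrate and right-handed substrate charged together that has reacted at 1.5 h
2. excess of left-handed product over right-handed product in the product at 1.5 h
3. excess of right-handed substrate over left-handed substrate among what is left of the two at 1.5 h
- free catalyst is single-handed; left-handed substrate and right-handed substrate are mirror images of each other, charged as a racemate, each of them at the stated concentration
- an excess is the difference of the two amounts in percent of their sum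
- an excess is below zero if the other one leads

In the winter run at 90.0 min, the right-handed substrate had lost 3.6 percentage points and the left-handed substrate 8.6 points, so the right-handed loss is smaller but is a second reaction that has to be counted, and one ratio is needed to tie the two losses together. The winter reading gives 2.53 and the summer reading 2.97, with mean s = 2.75, the selectivity factor: the logarithm of the fraction of left-handed substrate left, divided by the same logarithm for right-handed substrate. It is a reading, with 0.5 points of scatter on small losses. Taken as constant, it turns a fraction left of left-handed substrate into that of right-handed substrate, as its power 1/s.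

The forecast, with “so s is about 2.8”, slightly above this mean, gave c 22 %, eP 43 % and eS 12 %.

The flask gave c 21.3 %, eP 38.6 % and eS 10.1 %, and the forecast held within its margins.

    free catalyst + left-handed substrate ⇌ catalyst intermediate A (K = 27.0 M⁻¹, k = 44.0 M⁻¹ min⁻¹)
    coupling partner + catalyst intermediate A → free catalyst + left-handed product (k = 51.0 M⁻¹ min⁻¹)
    precatalyst → free catalyst (k = 0.0530 min⁻¹)
    free catalyst + right-handed substrate ⇌ catalyst intermediate B (K = 19.0 M⁻¹, k = 67.0 M⁻¹ min⁻¹)
    coupling partner + catalyst intermediate B → free catalyst + right-handed product (k = 22.0 M⁻¹ min⁻¹)
    coupling partner → decomposed reagent (k = 0.00450 min⁻¹)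

The quantity s contains no time, so the 62.1 % of catalyst still standing as precatalyst in the flask at 0.150 h does not enter it. In the flask at 1.5 h, 71 % of the left-handed substrate remained, which s turns into 88.1 % of right-handed substrate against a simulated 87 %, and into eS 11.0 %. The neighbouring flask, with 0.78 mol% of precatalyst, reached c 6.79 %, less than this flask. Its 91 % of left-handed substrate left gives by s 96.5 % of right-handed substrate against a simulated 96 %, and eS 3.15 % against a simulated 2.84 %.

All runs were computed for substances that don't exist, noise included.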